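The isocoumarin is traced back to an acyclic triyne. Ring A (C4a, C5, C6, C7, C8, C8a) is what a conjugated diyne (C6, C7, C8, C8a) and a single alkyne (C4a, C5) give on thermal cycloisomerization, and the Z enol ester joining them (C1, O2, C3, C4) becomes lactone ring B in the same event. The C7–C8 aryne formed is captured by the hindered ring C phenol, oxygen going to C8 under the influence of the C6 alkoxy group, so two rings and the diaryl ether arise in one operation. The precursor is a Z enynyl ester of a 5-alkoxypenta-2,4-diynoic acid, used with a protected 3-hydroxybenzoate.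

Key step: step 10

Remark: the C6 oxygen is carried as a methyl, not an ethyl, alkynyl ether, because ethyl alkynyl ethers lose ethylene to give ketenes (retro-ene) in the temperature range the cycloisomerization is expected to need, whereas a methyl ether has no β-hydrogen and falls at the end together with the other methyl ethers; locants C1 to C8a are those of the isocoumarin.

Step 1
Reactants: 1 hexanal; 2 3-bromoprop-1-yne
Product: 3 rac-non-1-yn-4-ol
Conditions: Zn dust, THF/satd aq NH4Cl, 0 °C to rt
Reagents that add atoms: none
Why: Barbier propargylation, in which the organozinc formed from the propargylic bromide adds to the aldehyde through its γ-carbon to give the homopropargylic alcohol; the carbinol centre forms racemic and is erased in step 2.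

Step 2
Reactants: 3 rac-non-1-yn-4-ol
Product: 4 non-1-yn-4-one
Conditions: Dess–Martin periodinane, CH2Cl2, 0 °C to rt; short silica pad, used at once
Reagents that add atoms: none
Why: Dess–Martin oxidation of a secondary alcohol under neutral conditions should give the β,γ-alkynyl ketone without the base that would isomerize it to the allenyl ketone.

Step 3
Reactants: 5 prop-2-ynoic acid
Product: 6 3-bromoprop-2-ynoic acid
Conditions: NBS, AgNO3 (cat.), acetone, rt, dark
Reagents that add atoms: N-bromosuccinimide, O=C1CCC(=O)N1Br
Why: Silver-catalysed electrophilic bromination of a terminal alkyne C–H bond, a standard entry to 1-bromoalkynes that leaves the carboxylic acid untouched.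

Step 4
Reactants: 7 2-chloro-1,1-dimethoxyethane
Product: 8 methoxyethyne
Conditions: NaNH2 (3 equiv), liq. NH3, −33 °C; then cold aq NH4Cl, distilled into cold THF
Reagents that add atoms: none
Why: Twofold elimination with NaNH2 (HCl, then methanol) turns the chloroacetal into sodium methoxyacetylide, the classic alkoxyacetylene synthesis, and cold protonation releases the volatile alkyne, which is kept in solution.

Step 5
Reactants: 8 methoxyethyne; 6 3-bromoprop-2-ynoic acid
Product: 9 5-methoxypenta-2,4-diynoic acid
Conditions: CuCl (cat.), NH2OH·HCl, aq BuNH2, MeOH, 0 °C; then cold aq NaHSO4 to pH 2, Et2O, used at once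
Reagents that add atoms: none
Why: Cadiot–Chodkiewicz coupling of the copper acetylide of 8 with the bromoalkyne, which is present as its carboxylate and so is shielded from amine addition; conjugation to the carboxyl group should temper the alkynyl ether during the brief cold acidification.

Step 6
Reactants: 9 5-methoxypenta-2,4-diynoic acid; 4 non-1-yn-4-one
Product: 12 (3Z)-non-3-en-1-yn-4-yl 5-methoxypenta-2,4-diynoate, via acid chloride 10 (not isolated), via potassium Z-enolate 11 (not isolated)
Conditions: 9, 1-chloro-N,N,2-trimethylprop-1-en-1-amine, CH2Cl2, 0 °C; 4, KN(SiMe3)2, THF, −78 °C; enolate cannulated into the acid chloride, −78 °C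
Reagents that add atoms: none
Why: Enolate O-acylation: KN(SiMe3)2 deprotonates the methylene between carbonyl and alkyne, the extended enolate should prefer the Z geometry (slim alkynyl group syn to oxygen, away from the pentyl chain), and the hard acid chloride, made without HCl by the chloroenamine so that the alkynyl ether is spared, should acylate the potassium enolate on oxygen, fixing the Z enol ester without creating a stereocenter.

Step 7
Reactants: 13 methyl 2,4-dihydroxy-6-pentylbenzoate
Product: 14 methyl 2,4-dimethoxy-6-pentylbenzoate
Conditions: MeI, K2CO3, DMF, 60 °C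
Reagents that add atoms: iodomethane, CI
Why: Williamson O-methylation of both phenols, the hydrogen-bonded one next to the ester needing DMF and warming, while the hindered methyl ester is not touched.

Step 8
Reactants: 14 methyl 2,4-dimethoxy-6-pentylbenzoate
Product: 15 methyl 3-formyl-4,6-dimethoxy-2-pentylbenzoate
Conditions: Cl2CHOMe, TiCl4, CH2Cl2, 0 °C; then ice-water
Reagents that add atoms: dichloro(methoxy)methane, COC(Cl)Cl; water, O
Why: Rieche formylation, an electrophilic aromatic substitution that should go to the ring position para to one methoxy group, ortho to the other and next to the pentyl chain (the site that resorcylate dimethyl ethers offer to electrophiles) and not between the two methoxy groups.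

Step 9
Reactants: 15 methyl 3-formyl-4,6-dimethoxy-2-pentylbenzoate
Product: 17 methyl 3-hydroxy-4,6-dimethoxy-2-pentylbenzoate, via aryl formate 16 (not isolated)
Conditions: mCPBA, CH2Cl2, 0 °C to rt; then K2CO3 (cat.), MeOH, rt
Reagents that add atoms: 3-chloroperoxybenzoic acid, OOC(=O)c1cccc(Cl)c1
Why: Dakin-type Baeyer–Villiger oxidation, in which the electron-rich aryl group migrates to oxygen and the resulting formate is methanolysed under base too mild to affect the doubly ortho-substituted methyl ester.

Step 10
Reactants: 12 (3Z)-non-3-en-1-yn-4-yl 5-methoxypenta-2,4-diynoate; 17 methyl 3-hydroxy-4,6-dimethoxy-2-pentylbenzoate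
Product: 19 methyl 4,6-dimethoxy-3-[(6-methoxy-1-oxo-3-pentyl-1H-isochromen-8-yl)oxy]-2-pentylbenzoate, via 7,8-aryne 18 (not isolated)
Conditions: 17 (3 equiv), 1,2-dichlorobenzene, 130 °C, slow addition of 12 (final 0.01 M), Ar
Reagents that add atoms: none
Why: Proposed new method: on heating, the diyne C6≡C7–C8≡C8a and the tethered alkyne C4a≡C5 should combine in a net [4+2] cycloisomerization (probably stepwise through a diradical) that forms C5–C6 and C4a–C8a and leaves aryne 18, across which the O–H of 17 then adds; the closest known reaction type is the thermal hexadehydro-Diels–Alder reaction of ester-tethered triynes with in situ O–H trapping of the aryne, extended here to a four-atom enol ester tether and a methoxy-capped diyne. Ring A closes as the six-membered carbocycle of the intramolecular [4+2] event, and ring B closes in the same event as the six-membered tether ring fused to it once C4a–C8a forms, the ester turning so that C3 and C8a lie on the same side of the C1–O2 bond. No stereocenter is created. O-arylation is secured over the ene-type C-arylation usual for phenols because both ortho positions and the para position of the hydroxyl group in 17 are substituted. The regiochemistry rests on the C6 methoxy group, whose inductive pull should make C8 the more electrophilic aryne carbon, so that oxygen bonds to C8 and hydrogen to C7, and on the Z enol ester set in step 6, without which the alkynes cannot reach each other.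

Step 11
Reactants: 19 methyl 4,6-dimethoxy-3-[(6-methoxy-1-oxo-3-pentyl-1H-isochromen-8-yl)oxy]-2-pentylbenzoate
Product: 20 4,6-dimethoxy-3-[(6-methoxy-1-oxo-3-pentyl-1H-isochromen-8-yl)oxy]-2-pentylbenzoic acid
Conditions: LiI, pyridine, reflux; then cold 1 M HCl
Reagents that add atoms: none
Why: Iodide cleaves the hindered ester by SN2 attack at the O-methyl carbon, so the shielded acyl carbon need not be approached, the lactone is spared, and the heating is done before the phenols are freed, when the acid is not yet prone to decarboxylation.

Step 12
Reactants: 20 4,6-dimethoxy-3-[(6-methoxy-1-oxo-3-pentyl-1H-isochromen-8-yl)oxy]-2-pentylbenzoic acid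
Product: 21 4,6-dihydroxy-3-[(6-hydroxy-1-oxo-3-pentyl-1H-isochromen-8-yl)oxy]-2-pentylbenzoic acid
Conditions: BBr3 (8 equiv), CH2Cl2, −78 °C to rt; ice-water quench, work-up below 25 °C
Reagents that add atoms: none
Why: Lewis acid cleavage of the three aryl methyl ethers by BBr3, which should leave the diaryl ether and the lactone intact, with a cold work-up to protect the 2,4-dihydroxybenzoic acid from decarboxylation.

Compound list
1 | hexanal | CCCCCC=O | starting material
2 | 3-bromoprop-1-yne | C#CCBr | starting material
3 | rac-non-1-yn-4-ol | C#CCC(O)CCCCC | intermediate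
4 | non-1-yn-4-one | C#CCC(=O)CCCCC | intermediate
5 | prop-2-ynoic acid | C#CC(=O)O | starting material
6 | 3-bromoprop-2-ynoic acid | BrC#CC(=O)O | intermediate
7 | 2-chloro-1,1-dimethoxyethane | COC(CCl)OC | starting material
8 | methoxyethyne | COC#C | intermediate
9 | 5-methoxypenta-2,4-diynoic acid | COC#CC#CC(=O)O | intermediate
10 | 5-methoxypenta-2,4-diynoyl chloride | COC#CC#CC(=O)Cl | intermediate
11 | potassium (3Z)-non-3-en-1-yn-4-olate | C#C/C=C(/CCCCC)[O-].[K+] | intermediate
12 | (3Z)-non-3-en-1-yn-4-yl 5-methoxypenta-2,4-diynoate | C#C/C=C(/CCCCC)OC(=O)C#CC#COC | intermediate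
13 | methyl 2,4-dihydroxy-6-pentylbenzoate | CCCCCc1cc(O)cc(O)c1C(=O)OC | starting material
14 | methyl 2,4-dimethoxy-6-pentylbenzoate | CCCCCc1cc(OC)cc(OC)c1C(=O)OC | intermediate
15 | methyl 3-formyl-4,6-dimethoxy-2-pentylbenzoate | CCCCCc1c(C=O)c(OC)cc(OC)c1C(=O)OC | intermediate
16 | methyl 3-(formyloxy)-4,6-dimethoxy-2-pentylbenzoate | CCCCCc1c(OC=O)c(OC)cc(OC)c1C(=O)OC | intermediate
17 | methyl 3-hydroxy-4,6-dimethoxy-2-pentylbenzoate | CCCCCc1c(O)c(OC)cc(OC)c1C(=O)OC | intermediate
18 | 7,8-didehydro-6-methoxy-3-pentyl-1H-isochromen-1-one | CCCCCC1=CC2=C(C#CC(OC)=C2)C(=O)O1 | intermediate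
19 | methyl 4,6-dimethoxy-3-[(6-methoxy-1-oxo-3-pentyl-1H-isochromen-8-yl)oxy]-2-pentylbenzoate | CCCCCc1cc2cc(OC)cc(Oc3c(OC)cc(OC)c(C(=O)OC)c3CCCCC)c2c(=O)o1 | intermediate
20 | 4,6-dimethoxy-3-[(6-methoxy-1-oxo-3-pentyl-1H-isochromen-8-yl)oxy]-2-pentylbenzoic acid | CCCCCc1cc2cc(OC)cc(Oc3c(OC)cc(OC)c(C(=O)O)c3CCCCC)c2c(=O)o1 | intermediate
21 | 4,6-dihydroxy-3-[(6-hydroxy-1-oxo-3-pentyl-1H-isochromen-8-yl)oxy]-2-pentylbenzoic acid | CCCCCc1cc2cc(O)cc(Oc3c(O)cc(O)c(C(=O)O)c3CCCCC)c2c(=O)o1 | target

Total step count: 12 steps.
Longest linear sequence: 6 steps (steps 7, 8, 9, 10, 11, 12; the branches through steps 1, 2, 6 and through steps 4, 5, 6 are equally long).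

Steps most likely to fail

Step 10. Ring closure through the six-membered enol ester tether may be slower than oligomerization of the polyyne or addition of the phenol to the electron-poor diyne. Capture of the aryne by the crowded hydroxyl group may also lose out to other ways in which the aryne is consumed. The fallback sets out from 17 and comes back at 19, using known chemistry only. Purchased methyl 2,4-dimethoxy-6-methylbenzoate F1 would be lithiated at the benzylic methyl group (LiN(iPr)2, THF, −78 °C) and acylated with N-methoxy-N-methylhexanamide to give methyl 2,4-dimethoxy-6-(2-oxoheptyl)benzoate F2. Acid-mediated enol lactonization (TsOH, toluene, reflux) should then give 6,8-dimethoxy-3-pentyl-1H-isochromen-1-one F3. BCl3 (CH2Cl2, −78 to 0 °C) should remove only the methyl group peri to the lactone carbonyl, giving 8-hydroxy-6-methoxy-3-pentyl-1H-isochromen-1-one F4. Tf2O and pyridine would convert this into 6-methoxy-1-oxo-3-pentyl-1H-isochromen-8-yl trifluoromethanesulfonate F5. Palladium-catalysed diaryl ether coupling of this electron-poor triflate with 17 (Pd(OAc)2, t-BuXPhos, K3PO4, toluene, 100 °C) should give 19.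

Step 6. Enolization may not be fully Z-selective, and acylation on carbon or isomerization toward the allenyl ketone may compete with acylation on oxygen. The fallback sets out from 4 and comes back at 12. Silylation under equilibrating conditions (t-BuMe2SiOTf, Et3N, CH2Cl2, −78 to 0 °C) would give tert-butyl(dimethyl){[(3Z)-non-3-en-1-yn-4-yl]oxy}silane F6. This is a stable enol ether whose geometry can be assigned and whose isomers can be separated. The purified Z isomer would then be unmasked with tetrabutylammonium difluorotriphenylsilicate in THF at −78 °C in the presence of acid chloride 10. The ammonium enolate should be acylated on oxygen with retention of geometry to give 12.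

Step 5. The alkynyl ether may be lost by hydration or amine addition during the aqueous coupling and acidification, and the free acid may add to its own alkynyl ether on standing. The fallback sets out from 8 and comes back at 10, so that no free acid is handled. Coupling of 8 with (bromoethynyl)trimethylsilane (Pd(PPh3)2Cl2, CuI, iPr2NH, THF) would give (4-methoxybuta-1,3-diyn-1-yl)trimethylsilane F7. Desilylation (K2CO3, MeOH) would give 1-methoxybuta-1,3-diyne F8, kept in solution. Lithiation (BuLi, THF, −78 °C) and carboxylation with CO2 would give lithium 5-methoxypenta-2,4-diynoate F9. The dry salt with oxalyl chloride in CH2Cl2 should give acid chloride 10 without HCl, and step 6 then proceeds as written.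

Further compounds
F1 | step 10 | methyl 2,4-dimethoxy-6-methylbenzoate | COC(=O)c1c(C)cc(OC)cc1OC
F2 | step 10 | methyl 2,4-dimethoxy-6-(2-oxoheptyl)benzoate | CCCCCC(=O)Cc1cc(OC)cc(OC)c1C(=O)OC
F3 | step 10 | 6,8-dimethoxy-3-pentyl-1H-isochromen-1-one | CCCCCc1cc2cc(OC)cc(OC)c2c(=O)o1
F4 | step 10 | 8-hydroxy-6-methoxy-3-pentyl-1H-isochromen-1-one | CCCCCc1cc2cc(OC)cc(O)c2c(=O)o1
F5 | step 10 | 6-methoxy-1-oxo-3-pentyl-1H-isochromen-8-yl trifluoromethanesulfonate | CCCCCc1cc2cc(OC)cc(OS(=O)(=O)C(F)(F)F)c2c(=O)o1
F6 | step 6 | tert-butyl(dimethyl){[(3Z)-non-3-en-1-yn-4-yl]oxy}silane | C#C/C=C(/CCCCC)O[Si](C)(C)C(C)(C)C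
F7 | step 5 | (4-methoxybuta-1,3-diyn-1-yl)trimethylsilane | COC#CC#C[Si](C)(C)C
F8 | step 5 | 1-methoxybuta-1,3-diyne | COC#CC#C
F9 | step 5 | lithium 5-methoxypenta-2,4-diynoate | COC#CC#CC(=O)[O-].[Li+]
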